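**Retrosynthetic overview**
1. Target 16 ⇐ reductive opening of endoperoxide 15 ⇐ [4+2] cycloaddition of singlet oxygen to bicyclic dienol ether 14; this one operation sets C4–OH and unveils C1=O and the 2′-OH.
2. 14 ⇐ face-selective epoxidation/isomerisation of enol ether 11; the C6 tertiary OH is set trans to the C2′ chain on the rigid dihydrofuran.
3. 11 ⇐ Birch reduction of (S)-2-alkyl-2,3-dihydrobenzofuran 10 ⇐ intramolecular C–O coupling of bromo alcohol 9.
4. 9 ⇐ 2-bromophenyl Grignard + (S)-epoxide 6 ⇐ (S)-epichlorohydrin 3 (the only source of chirality) + Grignard from Z-bromide 2.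
5. Ring order: the carbocycle is bought as the benzene ring; then the dihydrofuran ring (step 4); then the endoperoxide ring (step 7); both heterocycles are opened in the last operation.

Assumption: (7Z)-tetradec-7-en-1-ol (pheromone-grade), (S)-epichlorohydrin and 1-bromo-2-iodobenzene are purchasable; target atoms are numbered C1 (C=O) to C6 (C–OH) in the ring and C1′–C17′ in the side chain.

**Step 1**
Reactants: 1 (7Z)-tetradec-7-en-1-ol
Product: 2 (7Z)-1-bromotetradec-7-ene
Conditions: CBr4, PPh3, CH2Cl2, 0 °C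
Reagents that add atoms: carbon tetrabromide, BrC(Br)(Br)Br
Why: Appel bromination converts the primary alcohol into the bromide under neutral conditions that leave the Z-alkene untouched, and no stereocenter is involved.

**Step 2**
Reactants: 2 (7Z)-1-bromotetradec-7-ene; 3 (S)-epichlorohydrin
Product: 6 (2S)-2-[(8Z)-pentadec-8-en-1-yl]oxirane, via Grignard reagent 4 (not isolated), via chlorohydrin 5 (not isolated)
Conditions: Mg, THF; then 3, CuI (5 mol %), THF, −40 °C; then aq. NaOH, rt
Reagents that add atoms: none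
Why: Copper-catalysed Grignard opening at the CH2 terminus of the epoxide followed by Williamson ring closure of the chlorohydrin alkoxide relocates the oxirane without breaking any bond at the purchased stereocenter, which becomes C2′ of the target (S).

**Step 3**
Reactants: 6 (2S)-2-[(8Z)-pentadec-8-en-1-yl]oxirane; 7 1-bromo-2-iodobenzene
Product: 9 (2S,10Z)-1-(2-bromophenyl)heptadec-10-en-2-ol, via aryl Grignard 8 (not isolated)
Conditions: 7, i-PrMgCl·LiCl, THF, −40 °C; then 6, CuI (10 mol %), −40 → 0 °C; 1 M HCl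
Reagents that add atoms: none
Why: Selective iodine–magnesium exchange (Knochel) gives the 2-bromophenyl Grignard, which opens the terminal epoxide at its CH2 carbon in a copper-catalysed SN2 reaction, so the C2′ stereocenter is not touched.

**Step 4**
Reactants: 9 (2S,10Z)-1-(2-bromophenyl)heptadec-10-en-2-ol
Product: 10 (2S)-2-[(8Z)-pentadec-8-en-1-yl]-2,3-dihydro-1-benzofuran
Conditions: CuI (10 mol %), 3,4,7,8-tetramethyl-1,10-phenanthroline (20 mol %), Cs2CO3, toluene, 110 °C
Reagents that add atoms: none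
Why: Ullmann-type intramolecular O-arylation closes the five-membered ether through the alkoxide oxygen, so the C2′–O bond is never broken and the configuration is retained.

**Step 5**
Reactants: 10 (2S)-2-[(8Z)-pentadec-8-en-1-yl]-2,3-dihydro-1-benzofuran
Product: 11 (2S)-2-[(8Z)-pentadec-8-en-1-yl]-2,3,4,7-tetrahydro-1-benzofuran
Conditions: Li, NH3(l)/THF, t-BuOH, −78 °C
Reagents that add atoms: none
Why: Birch reduction protonates the two unsubstituted para-related positions (C4 and C7), leaving the donor-substituted C3a=C7a enol ether and the C5=C6 alkene, while the isolated Z-alkene and the stereocenter are inert to dissolving metal.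

**Step 6**
Reactants: 11 (2S)-2-[(8Z)-pentadec-8-en-1-yl]-2,3,4,7-tetrahydro-1-benzofuran
Product: 14 (2S,3aS)-2-[(8Z)-pentadec-8-en-1-yl]-2,3-dihydro-1-benzofuran-3a(4H)-ol, via epoxide 12 (not isolated), via silyl ether 13 (not isolated)
Conditions: DMDO (1.0 equiv, acetone-free, CH2Cl2), −78 °C; then 2,6-lutidine, TMSOTf, −78 → −30 °C; then K2CO3, MeOH, 0 °C; used crude
Reagents that add atoms: dimethyldioxirane (DMDO), CC1(C)OO1
Why: Electrophilic epoxidation picks the tetrasubstituted enol ether and should occur anti to the C2 chain on the near-planar dihydrofuran (the same 1,3-control as in alkylations of γ-substituted butyrolactone enolates, estimated about 5:1 or better), and a Noyori-type TMSOTf isomerisation of the epoxide through the C7a oxocarbenium ion (only C7 carries a proton to lose) followed by methanolysis of the silyl ether gives the tertiary alcohol trans to the chain, which is C6 of the target.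

**Step 7**
Reactants: 14 (2S,3aS)-2-[(8Z)-pentadec-8-en-1-yl]-2,3-dihydro-1-benzofuran-3a(4H)-ol
Product: 16 (4S,6R)-4,6-dihydroxy-6-[(2S,10Z)-2-hydroxyheptadec-10-en-1-yl]cyclohex-2-en-1-one, via endoperoxide 15 (not isolated)
Conditions: O2, hν (visible), tetraphenylporphyrin (cat.), CH2Cl2 (solid NaHCO3), −78 °C; then thiourea, MeOH–H2O, −78 → 20 °C
Reagents that add atoms: dioxygen (reacting as singlet oxygen), O=O
Why: Singlet oxygen adds in a [4+2] cycloaddition to the s-cis 1-alkoxy-1,3-diene on the face of the pseudo-axial allylic 3a-OH (hydrogen-bond steering, the other face being screened by the C2 chain), and thiourea reduction of the O–O bond gives the C4-OH cis to the C6-OH plus a hemiketal that collapses to the C1 enone and the free 2′-OH.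

**Compound list**
1 | (7Z)-tetradec-7-en-1-ol | CCCCCC/C=C\CCCCCCO | starting material
2 | (7Z)-1-bromotetradec-7-ene | CCCCCC/C=C\CCCCCCBr | intermediate
3 | (S)-epichlorohydrin, (2S)-2-(chloromethyl)oxirane | ClC[C@@H]1CO1 | starting material
4 | [(7Z)-tetradec-7-en-1-yl]magnesium bromide | CCCCCC/C=C\CCCCCC[Mg]Br | intermediate
5 | (2S,10Z)-1-chloroheptadec-10-en-2-ol | CCCCCC/C=C\CCCCCCC[C@H](O)CCl | intermediate
6 | (2S)-2-[(8Z)-pentadec-8-en-1-yl]oxirane | CCCCCC/C=C\CCCCCCC[C@H]1CO1 | intermediate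
7 | 1-bromo-2-iodobenzene | Brc1ccccc1I | starting material
8 | (2-bromophenyl)magnesium chloride | Brc1ccccc1[Mg]Cl | intermediate
9 | (2S,10Z)-1-(2-bromophenyl)heptadec-10-en-2-ol | CCCCCC/C=C\CCCCCCC[C@H](O)Cc1ccccc1Br | intermediate
10 | (2S)-2-[(8Z)-pentadec-8-en-1-yl]-2,3-dihydro-1-benzofuran | CCCCCC/C=C\CCCCCCC[C@H]1Cc2ccccc2O1 | intermediate
11 | (2S)-2-[(8Z)-pentadec-8-en-1-yl]-2,3,4,7-tetrahydro-1-benzofuran | CCCCCC/C=C\CCCCCCC[C@H]1CC2=C(O1)CC=CC2 | intermediate
12 | (2S,3aS,7aS)-3a,7a-epoxy-2-[(8Z)-pentadec-8-en-1-yl]-2,3,3a,4,7,7a-hexahydro-1-benzofuran (epoxide oxygen trans to the C2 chain) | CCCCCC/C=C\CCCCCCC[C@H]1C[C@@]23CC=CC[C@@]2(O3)O1 | intermediate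
13 | trimethyl{[(2S,3aS)-2-[(8Z)-pentadec-8-en-1-yl]-2,3-dihydro-1-benzofuran-3a(4H)-yl]oxy}silane | CCCCCC/C=C\CCCCCCC[C@H]1C[C@@]2(O[Si](C)(C)C)CC=CC=C2O1 | intermediate
14 | (2S,3aS)-2-[(8Z)-pentadec-8-en-1-yl]-2,3-dihydro-1-benzofuran-3a(4H)-ol (3a-OH trans to the C2 chain) | CCCCCC/C=C\CCCCCCC[C@H]1C[C@@]2(O)CC=CC=C2O1 | intermediate
15 | (2S,3aR,5S,7aS)-5,7a-epidioxy-2-[(8Z)-pentadec-8-en-1-yl]-2,3,4,5-tetrahydro-1-benzofuran-3a(7aH)-ol (peroxide bridge cis to the 3a-OH) | CCCCCC/C=C\CCCCCCC[C@H]1C[C@@]2(O)C[C@H]3C=C[C@]2(O1)OO3 | intermediate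
16 | (4S,6R)-4,6-dihydroxy-6-[(2S,10Z)-2-hydroxyheptadec-10-en-1-yl]cyclohex-2-en-1-one | CCCCCC/C=C\CCCCCCC[C@H](O)C[C@@]1(O)C[C@H](O)C=CC1=O | target

**Totals and risks**
Total step count: 7. Longest linear sequence: 7 (1 → 2 → 6 → 9 → 10 → 11 → 14 → 16).

Most likely to fail, step 5: the Birch reduction of the cyclic aryl ether may suffer C–O cleavage or incomplete reduction. The fallback reverses the order of ring closure and reduction; it sets out from 6 and comes back at 11. Epoxide 6 is opened with 2-methoxyphenylmagnesium bromide (CuI cat.) to (2S,10Z)-1-(2-methoxyphenyl)heptadec-10-en-2-ol F1. Birch reduction of this ordinary anisole (Li, NH3, t-BuOH) gives (2S,10Z)-1-(2-methoxycyclohexa-1,4-dien-1-yl)heptadec-10-en-2-ol F2. PPTS-catalysed intramolecular enol-ether exchange (benzene, 4 Å sieves, loss of methanol) then closes the dihydrofuran to 11.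

Most likely to fail, step 6: facial selectivity of the epoxidation may be modest, and 14 is an acid-labile arene hydrate that can aromatise back to 10 during the TMSOTf treatment. The fallback sets out from 11 and comes back at 14. Epoxide 12 is quenched with methanol instead of being isomerised, giving the stable, chromatographable α-hydroxy ketal (2S,3aS,7aR)-7a-methoxy-2-[(8Z)-pentadec-8-en-1-yl]-2,3,4,7-tetrahydro-1-benzofuran-3a(7aH)-ol F3, from which the unwanted C3a epimer is removed. A Gassman ketal-to-enol-ether elimination (TMSOTf, i-Pr2NEt, −20 °C) then gives silyl ether 13, and K2CO3/MeOH returns 14.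

Most likely to fail, step 7: the singlet-oxygen addition may show poor facial selectivity, or the α-hydroxy peroxyketal 15 may fragment. The fallback replaces the cycloaddition by hydroxyl-directed epoxidation and E1cB opening; it sets out from 11 and comes back at 16. Epoxide 12 (DMDO) is hydrolysed with aqueous NaHCO3/THF to (2S)-2-hydroxy-2-[(2S,10Z)-2-hydroxyheptadec-10-en-1-yl]cyclohex-4-en-1-one F4. VO(acac)2/t-BuOOH epoxidation directed by the homoallylic tertiary OH gives (2R,4S,5R)-4,5-epoxy-2-hydroxy-2-[(2S,10Z)-2-hydroxyheptadec-10-en-1-yl]cyclohexan-1-one F5, with the epoxide cis to the ring OH. DBU then opens the β,γ-epoxy ketone to the γ-hydroxy enone 16.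

**Further compounds**
F1 | step 5 | (2S,10Z)-1-(2-methoxyphenyl)heptadec-10-en-2-ol | CCCCCC/C=C\CCCCCCC[C@H](O)Cc1ccccc1OC
F2 | step 5 | (2S,10Z)-1-(2-methoxycyclohexa-1,4-dien-1-yl)heptadec-10-en-2-ol | CCCCCC/C=C\CCCCCCC[C@H](O)CC1=C(OC)CC=CC1
F3 | step 6 | (2S,3aS,7aR)-7a-methoxy-2-[(8Z)-pentadec-8-en-1-yl]-2,3,4,7-tetrahydro-1-benzofuran-3a(7aH)-ol | CCCCCC/C=C\CCCCCCC[C@H]1C[C@@]2(O)CC=CC[C@@]2(OC)O1
F4 | step 7 | (2S)-2-hydroxy-2-[(2S,10Z)-2-hydroxyheptadec-10-en-1-yl]cyclohex-4-en-1-one | CCCCCC/C=C\CCCCCCC[C@H](O)C[C@@]1(O)CC=CCC1=O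
F5 | step 7 | (2R,4S,5R)-4,5-epoxy-2-hydroxy-2-[(2S,10Z)-2-hydroxyheptadec-10-en-1-yl]cyclohexan-1-one | CCCCCC/C=C\CCCCCCC[C@H](O)C[C@@]1(O)C[C@@H]2O[C@@H]2CC1=O
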